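The γ‑lactone (O1, C2, C3, C3a, C7a; benzofuranone numbering) is cut at C3–C2. C3 is first installed as the CH2 of a cyclopropane across C3a–C4, delivered cis to O1 by the C7a hydroxyl, which then carries C2 as a phenyl carbonate. In the key step SmI2 reduces the C5 ketone of this bicyclo[4.1.0]heptanone: strain release cleaves C4–C3, the C3 radical is reduced to an alkylsamarium and closes the lactone onto C2, unveiling quaternary C3a and the C4 methylene of the cyclohexanone ring in one operation. It exploits the cis‑1,3 relation of O1 and C3 across C7a–C3a and the C5 carbonyl that flanks C4.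

Key step: step 7

Remark: locants O1, C2, C3, C3a, C4 to C7 and C7a are those of the benzofuran‑2,5‑dione core of the target and are kept for all intermediates; farnesyl means (2E,6E)‑3,7,11‑trimethyldodeca‑2,6,10‑trien‑1‑yl; 1 and 4 are assumed to be purchased.

Step 1
Reactants: 1 1,4-dioxaspiro[4.5]dec-6-en-8-one
Product: 2 7-iodo-1,4-dioxaspiro[4.5]dec-6-en-8-one
Conditions: I2, pyridine, CH2Cl2, 0 °C to rt
Reagents that add atoms: iodine, II
Why: α‑Iodination of a cyclic enone by the iodine–pyridine addition–elimination sequence (Baylis–Hillman‑type) is reliable and should leave the dioxolane untouched.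

Step 2
Reactants: 2 7-iodo-1,4-dioxaspiro[4.5]dec-6-en-8-one
Product: 3 (8R)-7-iodo-1,4-dioxaspiro[4.5]dec-6-en-8-ol
Conditions: (S)-2-methyl-CBS-oxazaborolidine (10 mol %), BH3·SMe2, THF, −20 °C; MeOH, then aqueous work-up
Reagents that add atoms: none
Why: Corey–Bakshi–Shibata reduction, in which the iodoalkenyl arm behaves as the large group so that the (S)‑catalyst should deliver hydride to the face giving the (8R)‑carbinol, the future C7a.

Step 3
Reactants: 3 (8R)-7-iodo-1,4-dioxaspiro[4.5]dec-6-en-8-ol; 4 (2E,6E)-farnesyl bromide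
Product: 7 (8R)-7-[(2E,6E)-farnesyl]-1,4-dioxaspiro[4.5]dec-6-en-8-ol, via dilithio alkoxide 5 (not isolated), via alkenylzinc bromide 6 (not isolated)
Conditions: t-BuLi (3 equiv), Et2O, −78 °C; ZnBr2, THF, −78 to 0 °C; 4, Pd(PPh3)4 (5 mol %), 0 °C to rt; aq. NH4Cl
Reagents that add atoms: none
Why: Negishi alkenyl–allyl coupling, in which the alkenylzinc should attack the unsubstituted terminus of the farnesyl π‑allylpalladium with retention of the 2E geometry while the carbinol centre is untouched.

Step 4
Reactants: 7 (8R)-7-[(2E,6E)-farnesyl]-1,4-dioxaspiro[4.5]dec-6-en-8-ol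
Product: 8 ethylene ketal of (1R,5R,6S)-6-farnesyl-5-hydroxybicyclo[4.1.0]heptan-2-one (cyclopropane CH2 cis to OH)
Conditions: Et2Zn (2 equiv), CH2I2 (2 equiv), CH2Cl2, −20 to 0 °C
Reagents that add atoms: diiodomethane, ICI
Why: Hydroxyl‑directed Simmons–Smith cyclopropanation (Furukawa reagent), in which the zinc alkoxide delivers CH2 to its own face, setting C3a and C4 with C3 cis to O1, and in which directed delivery should outpace attack on the remote chain alkenes.

Step 5
Reactants: 8 ethylene ketal of (1R,5R,6S)-6-farnesyl-5-hydroxybicyclo[4.1.0]heptan-2-one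
Product: 9 phenyl carbonate of 8
Conditions: PhOCOCl, pyridine, DMAP (cat.), CH2Cl2, 0 °C to rt
Reagents that add atoms: phenyl chloroformate, O=C(Cl)Oc1ccccc1
Why: Acylation of the secondary alcohol with a chloroformate under nucleophilic catalysis, which places the future C2 on O1 as an electrophilic aryl carbonate.

Step 6
Reactants: 9 phenyl carbonate of 8
Product: 10 phenyl carbonate of (1R,5R,6S)-6-farnesyl-5-hydroxybicyclo[4.1.0]heptan-2-one
Conditions: PPTS (0.2 equiv), acetone/H2O (10:1), 50 °C
Reagents that add atoms: water, O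
Why: Acid‑catalysed ketal hydrolysis, eased by the cyclopropane‑stabilised oxocarbenium ion and mild enough for the carbonate, the cyclopropane and the trisubstituted alkenes.

Step 7
Reactants: 10 phenyl carbonate of (1R,5R,6S)-6-farnesyl-5-hydroxybicyclo[4.1.0]heptan-2-one
Product: 12 (3aR,7aR)-3a-[(2E,6E)-farnesyl]hexahydro-1-benzofuran-2,5-dione (cis-fused keto lactone), via alkylsamarium enolate 11 (not isolated)
Conditions: SmI2 (2.5 equiv), HMPA (10 equiv), THF, −78 to 0 °C; pH 7 phosphate buffer
Reagents that add atoms: none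
Why: Proposed new method: electron transfer from SmI2 to the C5 ketone gives a ketyl whose cyclopropane fragments at the exocyclic C4–C3 bond, leaving a trivalent‑samarium enolate (C4=C5) and a primary C3 radical; a second SmI2 reduces this radical to a C3 alkylsamarium, which attacks the phenyl carbonate on O1 and expels phenoxide, so that C3–C2 is the bond that closes the ring. Each stage has a close known relative (SmI2 reductive opening of cyclopropyl ketones, capture of SmI2‑generated alkylsamariums by acylating agents, Barbier‑type intramolecular nucleophilic acyl substitution of iodoalkyl esters), but their union on a cyclopropyl ketone carbonate is new. The γ‑lactone closes by 5‑exo‑trig addition–elimination at the carbonate carbonyl, and no other ring is formed. No stereocentre is created: C3a and C7a are those of 10, C4 becomes a methylene when the enolate is protonated, and the cis ring fusion follows from the cis placement of C3 and O1 set in step 4. The step needs C4–C3 to break in preference to C4–C3a, which the better overlap of the exocyclic bond with the ketyl orbital in the bicyclo[4.1.0]heptanone should secure, and it needs radical reduction to outrun hydrogen abstraction, which HMPA and the absence of a proton source should provide. The C3 radical can reach the chain and ring alkenes only in 4‑exo or 5‑endo modes, no acyl radical is ever formed, and the ketone stays masked as its enolate until the quench.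

Step 8
Reactants: 12 (3aR,7aR)-3a-[(2E,6E)-farnesyl]hexahydro-1-benzofuran-2,5-dione
Product: 13 CNP0400313.1, (3aR,7aR)-3a-[(2E,6E)-farnesyl]-3,3a,4,7a-tetrahydro-1-benzofuran-2,5-dione
Conditions: IBX (1.5 equiv), 4-methoxypyridine N-oxide (1.5 equiv), DMSO, rt
Reagents that add atoms: none
Why: IBX dehydrogenation of a ketone through its enol, regiospecific here because quaternary C3a has no hydrogen, so that only the C6–C7 bond can be desaturated and C7a is not touched.

Compound list
1 | 1,4-dioxaspiro[4.5]dec-6-en-8-one | O=C1C=CC2(CC1)OCCO2 | starting material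
2 | 7-iodo-1,4-dioxaspiro[4.5]dec-6-en-8-one | O=C1C(I)=CC2(CC1)OCCO2 | intermediate
3 | (8R)-7-iodo-1,4-dioxaspiro[4.5]dec-6-en-8-ol | O[C@H]1C(I)=CC2(CC1)OCCO2 | intermediate
4 | (2E,6E)-farnesyl bromide | CC(C)=CCC/C(C)=C/CC/C(C)=C/CBr | starting material
5 | dilithio alkoxide of 3 (lithium alkoxide, C7 alkenyllithium) | [Li]O[C@H]1C([Li])=CC2(CC1)OCCO2 | intermediate
6 | alkenylzinc bromide of 3 (lithium alkoxide) | [Li]O[C@H]1C([Zn]Br)=CC2(CC1)OCCO2 | intermediate
7 | (8R)-7-[(2E,6E)-farnesyl]-1,4-dioxaspiro[4.5]dec-6-en-8-ol | CC(C)=CCC/C(C)=C/CC/C(C)=C/CC1=CC2(CC[C@H]1O)OCCO2 | intermediate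
8 | ethylene ketal of (1R,5R,6S)-6-farnesyl-5-hydroxybicyclo[4.1.0]heptan-2-one | CC(C)=CCC/C(C)=C/CC/C(C)=C/C[C@]12C[C@H]1C3(OCCO3)CC[C@H]2O | intermediate
9 | phenyl carbonate of 8 | CC(C)=CCC/C(C)=C/CC/C(C)=C/C[C@]12C[C@H]1C3(OCCO3)CC[C@H]2OC(=O)Oc4ccccc4 | intermediate
10 | phenyl carbonate of (1R,5R,6S)-6-farnesyl-5-hydroxybicyclo[4.1.0]heptan-2-one | CC(C)=CCC/C(C)=C/CC/C(C)=C/C[C@]12C[C@H]1C(=O)CC[C@H]2OC(=O)Oc3ccccc3 | intermediate
11 | alkylsamarium enolate: phenyl (1R,2S)-2-[(diiodosamaryl)methyl]-4-[(diiodosamaryl)oxy]-2-farnesylcyclohex-3-en-1-yl carbonate | CC(C)=CCC/C(C)=C/CC/C(C)=C/C[C@]1(C[Sm](I)I)C=C(O[Sm](I)I)CC[C@H]1OC(=O)Oc2ccccc2 | intermediate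
12 | (3aR,7aR)-3a-[(2E,6E)-farnesyl]hexahydro-1-benzofuran-2,5-dione | CC(C)=CCC/C(C)=C/CC/C(C)=C/C[C@]12CC(=O)CC[C@H]1OC(=O)C2 | intermediate
13 | CNP0400313.1, (3aR,7aR)-3a-[(2E,6E)-farnesyl]-3,3a,4,7a-tetrahydro-1-benzofuran-2,5-dione | CC(C)=CCC/C(C)=C/CC/C(C)=C/C[C@]12CC(=O)C=C[C@H]1OC(=O)C2 | target

Total step count: 8. Longest linear sequence: 8 steps (1 to 13); 4 enters in step 3.

Steps most likely to fail

1. Step 7 (Proposed new method). What may go wrong: the ring‑opened C3 radical or alkylsamarium is quenched by hydrogen abstraction or protonation before acyl transfer, or the endocyclic C4–C3a bond cleaves instead, with ring enlargement. Fallback with known chemistry, from 10 back to 12: iodotrimethylsilane buffered with 2,6‑di‑tert‑butylpyridine (CH2Cl2, −40 to 0 °C) should open the cyclopropane by homoconjugate attack of iodide at the unsubstituted C3. This would give phenyl (1R,2S)-2-farnesyl-2-(iodomethyl)-4-(trimethylsilyloxy)cyclohex-3-en-1-yl carbonate F1, in which the ketone is masked as its silyl enol ether. t‑BuLi (2 equiv, Et2O/pentane, −78 °C) should then effect iodine–lithium exchange, and the alkyllithium should cyclise onto the carbonate (exchange‑initiated intramolecular acylation, Parham‑type) to the lactone silyl enol ether (3aS,7aR)-3a-farnesyl-5-(trimethylsilyloxy)-3a,6,7,7a-tetrahydro-1-benzofuran-2(3H)-one F2. Dilute acid on work‑up should hydrolyse F2 to 12.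

2. Step 3. What may go wrong: O‑allylation of the alkoxide by the farnesyl π‑allylpalladium, or erosion of regio‑ and E/Z‑integrity within that π‑allyl. Fallback, from 3 back to 7: silylation (TBSCl, imidazole, DMF) should give tert-butyl{[(8R)-7-iodo-1,4-dioxaspiro[4.5]dec-6-en-8-yl]oxy}dimethylsilane F3. Iodine–lithium exchange (t‑BuLi, 2 equiv, Et2O, −78 °C), transmetalation with MgBr2·OEt2 and Li2CuCl4‑catalysed SN2 coupling with 4, which involves no π‑allyl intermediate, should give tert-butyl{[(8R)-7-farnesyl-1,4-dioxaspiro[4.5]dec-6-en-8-yl]oxy}dimethylsilane F4. TBAF in THF should then return 7.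

3. Step 8. What may go wrong: the oxidation stalls through the unproductive C4 enol, or allylic positions of the chain are oxidised. Fallback, from 12 back to 13 (Saegusa–Ito oxidation): kinetic deprotonation at the less hindered C6 and silylation (LDA, TMSCl, THF, −78 °C) should give (3aR,7aR)-3a-farnesyl-5-(trimethylsilyloxy)-3a,4,7,7a-tetrahydro-1-benzofuran-2(3H)-one F5. Pd(OAc)2 in MeCN at rt should then give 13.

Further compounds
F1 | step 7 | phenyl (1R,2S)-2-farnesyl-2-(iodomethyl)-4-(trimethylsilyloxy)cyclohex-3-en-1-yl carbonate | CC(C)=CCC/C(C)=C/CC/C(C)=C/C[C@]1(CI)C=C(O[Si](C)(C)C)CC[C@H]1OC(=O)Oc2ccccc2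
F2 | step 7 | (3aS,7aR)-3a-farnesyl-5-(trimethylsilyloxy)-3a,6,7,7a-tetrahydro-1-benzofuran-2(3H)-one | CC(C)=CCC/C(C)=C/CC/C(C)=C/C[C@]12C=C(O[Si](C)(C)C)CC[C@H]1OC(=O)C2
F3 | step 3 | tert-butyl{[(8R)-7-iodo-1,4-dioxaspiro[4.5]dec-6-en-8-yl]oxy}dimethylsilane | CC(C)(C)[Si](C)(C)O[C@H]1C(I)=CC2(CC1)OCCO2
F4 | step 3 | tert-butyl{[(8R)-7-farnesyl-1,4-dioxaspiro[4.5]dec-6-en-8-yl]oxy}dimethylsilane | CC(C)=CCC/C(C)=C/CC/C(C)=C/CC1=CC2(CC[C@H]1O[Si](C)(C)C(C)(C)C)OCCO2
F5 | step 8 | (3aR,7aR)-3a-farnesyl-5-(trimethylsilyloxy)-3a,4,7,7a-tetrahydro-1-benzofuran-2(3H)-one | CC(C)=CCC/C(C)=C/CC/C(C)=C/C[C@]12CC(O[Si](C)(C)C)=CC[C@H]1OC(=O)C2
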